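**Strategy.** The 2,4-disubstituted imidazole is cut at two bonds that lie opposite each other, C4–C5 and C2–N3. This leaves a C2–N1–C5 fragment, supplied as the azomethine-ylide portion of a glycine-derived münchnone carrying the 6-bromoindol-3-yl group on the future C2 (C5 stays C–H), and an N3–C4 fragment, supplied as the N-tosyl imine of indole-3-carbaldehyde. One operation (cyclodehydration, [3+2] cycloaddition, loss of CO2 and sulfinic acid) builds the complete aromatic ring with both indoles in place. The precursor is an N-aroyl-N-(2,4-dimethoxybenzyl)glycine with both indole nitrogens tosylated; acidolysis of the benzyl group and hydroxide detosylation finish the synthesis.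

Key step: step 8

Remark: nortopsentin B has no stereogenic element, so no stereocontrol is needed and the route delivers the single achiral compound as drawn.

**Step 1**
Reactants: 1 6-bromo-1H-indole-3-carbaldehyde
Product: 2 6-bromo-1-tosyl-1H-indole-3-carbaldehyde
Conditions: TsCl, Et3N, DMAP (cat.), CH2Cl2, 0 °C → rt
Reagents that add atoms: p-toluenesulfonyl chloride, Cc1ccc(cc1)S(Cl)(=O)=O
Why: N-sulfonylation; the 3-formyl group acidifies the indole N–H enough for Et3N/DMAP to deliver the sulfonamide, which later keeps this nitrogen inert toward the dipole.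

**Step 2**
Reactants: 2 6-bromo-1-tosyl-1H-indole-3-carbaldehyde
Product: 3 6-bromo-1-tosyl-1H-indole-3-carboxylic acid
Conditions: NaClO2, NaH2PO4, 2-methyl-2-butene, t-BuOH/THF/H2O, rt
Reagents that add atoms: sodium chlorite, [Na+].[O-]Cl=O
Why: Pinnick oxidation converts the aldehyde into the acid under buffered, near-neutral conditions that spare the N-sulfonyl group and the aryl bromide, with 2-methyl-2-butene scavenging hypochlorous acid before it can chlorinate the indole.

**Step 3**
Reactants: 3 6-bromo-1-tosyl-1H-indole-3-carboxylic acid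
Product: 4 6-bromo-1-tosyl-1H-indole-3-carbonyl chloride
Conditions: (COCl)2, DMF (cat.), CH2Cl2, 0 °C → rt; evaporate, use crude
Reagents that add atoms: oxalyl chloride, ClC(=O)C(=O)Cl
Why: DMF-catalysed (Vilsmeier-type) chlorination of the carboxylic acid gives the acyl chloride, and since all by-products are gases the crude chloride can be used after evaporation.

**Step 4**
Reactants: 5 glycine; 6 2,4-dimethoxybenzaldehyde
Product: 8 N-(2,4-dimethoxybenzyl)glycine, via Schiff-base sodium salt 7 (not isolated)
Conditions: NaOH (1 equiv), MeOH/H2O, rt; NaBH4, 0 °C → rt; HCl to pH ≈ 6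
Reagents that add atoms: none
Why: Reductive amination of an amino acid through its preformed Schiff base; the aldehyde is consumed as the imine before the hydride is added, so the secondary amine should not be alkylated a second time, and the zwitterion is collected at its isoelectric point.

**Step 5**
Reactants: 8 N-(2,4-dimethoxybenzyl)glycine; 4 6-bromo-1-tosyl-1H-indole-3-carbonyl chloride
Product: 11 N-(6-bromo-1-tosylindole-3-carbonyl)-N-(2,4-dimethoxybenzyl)glycine, via silyl ester of the amino acid 9 (not isolated), via silyl ester of the amide 10 (not isolated)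
Conditions: 8, TMSCl (1.1 equiv), iPr2NEt (3 equiv), CH2Cl2, 40 °C; then 4, 0 °C → rt; aq. citric acid work-up
Reagents that add atoms: none
Why: Transient silyl-ester protection followed by N-acylation with an acyl chloride (amide formation); the silyl ester dissolves the amino acid and masks the carboxyl group, the secondary amine is the only strong nucleophile left, and the ester falls off in the mildly acidic work-up, so no separate ester cleavage that could endanger the sulfonamide or the acid-labile benzyl group is required.

**Step 6**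
Reactants: 12 1H-indole-3-carbaldehyde
Product: 13 1-tosyl-1H-indole-3-carbaldehyde
Conditions: TsCl, Et3N, DMAP (cat.), CH2Cl2, 0 °C → rt
Reagents that add atoms: p-toluenesulfonyl chloride, Cc1ccc(cc1)S(Cl)(=O)=O
Why: The same N-sulfonylation as in step 1; the tosyl group also damps the donor effect of the indole nitrogen and so raises the electrophilicity of the aldehyde and of its imine.

**Step 7**
Reactants: 13 1-tosyl-1H-indole-3-carbaldehyde; 14 p-toluenesulfonamide
Product: 15 (E)-4-methyl-N-[(1-tosyl-1H-indol-3-yl)methylidene]benzenesulfonamide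
Conditions: Ti(OEt)4 (2 equiv), CH2Cl2, 40 °C; brief aqueous quench, filtration, crystallisation
Reagents that add atoms: none
Why: Titanium(IV)-mediated dehydrative condensation of an aldehyde with a primary sulfonamide gives the N-sulfonyl aldimine, titanium ethoxide acting as Lewis acid and water scavenger, and the conjugated E isomer is the thermodynamic product.

**Step 8**
Reactants: 11 N-(6-bromo-1-tosylindole-3-carbonyl)-N-(2,4-dimethoxybenzyl)glycine; 15 (E)-N-tosyl imine of 1-tosylindole-3-carbaldehyde
Product: 18 1-(2,4-dimethoxybenzyl)-2-(6-bromo-1-tosylindol-3-yl)-4-(1-tosylindol-3-yl)imidazole, via münchnone 16 (not isolated), via bicyclic cycloadduct 17 (not isolated)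
Conditions: DIC (1.5 equiv), 15 (2.5 equiv), CH2Cl2, rt; 11 added slowly by syringe pump, then rt → 40 °C
Reagents that add atoms: none
Why: DIC turns the carboxyl group of 11 into an O-acylisourea that is attacked by the amide oxygen (5-exo-trig cyclodehydration), and loss of the acidic ring C–H proton gives the mesoionic oxazolium-5-olate 16, whose C2–N3–C4 unit is an azomethine ylide. This dipole adds across the C=N bond of 15 in a [3+2] cycloaddition (concerted, or a fast Mannich addition/ring closure), forming the imidazole C4–C5 and C2–N3 bonds in bicyclic lactone 17; cycloreversion then expels CO2, and the resulting ylide ejects toluenesulfinate from N3 and loses the C4 proton to give aromatic 18. The closest known reaction type is the carbodiimide-mediated cycloaddition of münchnones from N-acyl-N-benzylglycines with N-sulfonyl aldimines, which gives 1,2,4-trisubstituted imidazoles. The imidazole is the only ring closed, and it closes by intermolecular two-bond [3+2] annulation followed by extrusion, not by cyclisation of a chain; no stereocentre remains, because the three of 17 are erased on aromatisation. The step needs regioselectivity (indolyl at C4, not C5) and cross-reaction in preference to self-condensation: the first follows from pairing the nucleophilic unsubstituted ylide carbon with the strongly electrophilic sulfonyl-imine carbon and the sulfonamide nitrogen with the oxazolium C2, the second from slow addition of 11 to an excess of 15. Both indole nitrogens carry tosyl groups so that no N–H can protonate or acylate the dipole and the imine stays electrophilic.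

**Step 9**
Reactants: 18 1-(2,4-dimethoxybenzyl)-2-(6-bromo-1-tosylindol-3-yl)-4-(1-tosylindol-3-yl)imidazole
Product: 19 2-(6-bromo-1-tosyl-1H-indol-3-yl)-4-(1-tosyl-1H-indol-3-yl)-1H-imidazole
Conditions: TFA, anisole (5 equiv), 70 °C
Reagents that add atoms: none
Why: Acidolytic N-debenzylation (SN1); protonation at N3 makes the imidazole a leaving group, the 2,4-dimethoxybenzyl cation departs and is captured by anisole in a Friedel–Crafts alkylation, while both electron-poor N-tosylindoles resist the cation and the acid.

**Step 10**
Reactants: 19 2-(6-bromo-1-tosyl-1H-indol-3-yl)-4-(1-tosyl-1H-indol-3-yl)-1H-imidazole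
Product: 20 nortopsentin B, 2-(6-bromo-1H-indol-3-yl)-4-(1H-indol-3-yl)-1H-imidazole
Conditions: NaOH (2 M aq., excess), 1,4-dioxane, 80 °C; neutralise with aq. NH4Cl
Reagents that add atoms: none
Why: Nucleophilic desulfonylation; hydroxide attacks sulfur and the indolide anions leave, an alcohol-free medium being chosen so that no alkyl tosylate forms that could N-alkylate the product, and the aryl bromide is inert to aqueous base.

**Compound list**

1 | 6-bromo-1H-indole-3-carbaldehyde | O=Cc1c[nH]c2cc(Br)ccc12 | starting material
2 | 6-bromo-1-tosyl-1H-indole-3-carbaldehyde | O=Cc1cn(S(=O)(=O)c2ccc(C)cc2)c2cc(Br)ccc12 | intermediate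
3 | 6-bromo-1-tosyl-1H-indole-3-carboxylic acid | OC(=O)c1cn(S(=O)(=O)c2ccc(C)cc2)c2cc(Br)ccc12 | intermediate
4 | 6-bromo-1-tosyl-1H-indole-3-carbonyl chloride | ClC(=O)c1cn(S(=O)(=O)c2ccc(C)cc2)c2cc(Br)ccc12 | intermediate
5 | glycine | NCC(=O)O | starting material
6 | 2,4-dimethoxybenzaldehyde | COc1ccc(C=O)c(OC)c1 | starting material
7 | sodium (E)-N-(2,4-dimethoxybenzylidene)glycinate (not isolated) | COc1ccc(/C=N/CC(=O)[O-])c(OC)c1.[Na+] | intermediate
8 | N-(2,4-dimethoxybenzyl)glycine | COc1ccc(CNCC(=O)O)c(OC)c1 | intermediate
9 | trimethylsilyl N-(2,4-dimethoxybenzyl)glycinate (not isolated) | COc1ccc(CNCC(=O)O[Si](C)(C)C)c(OC)c1 | intermediate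
10 | trimethylsilyl N-(6-bromo-1-tosylindole-3-carbonyl)-N-(2,4-dimethoxybenzyl)glycinate (not isolated) | C[Si](C)(C)OC(=O)CN(Cc1ccc(OC)cc1OC)C(=O)c1cn(S(=O)(=O)c2ccc(C)cc2)c2cc(Br)ccc12 | intermediate
11 | N-(6-bromo-1-tosylindole-3-carbonyl)-N-(2,4-dimethoxybenzyl)glycine | OC(=O)CN(Cc1ccc(OC)cc1OC)C(=O)c1cn(S(=O)(=O)c2ccc(C)cc2)c2cc(Br)ccc12 | intermediate
12 | 1H-indole-3-carbaldehyde | O=Cc1c[nH]c2ccccc12 | starting material
13 | 1-tosyl-1H-indole-3-carbaldehyde | O=Cc1cn(S(=O)(=O)c2ccc(C)cc2)c2ccccc12 | intermediate
14 | p-toluenesulfonamide | Cc1ccc(cc1)S(N)(=O)=O | starting material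
15 | (E)-4-methyl-N-[(1-tosyl-1H-indol-3-yl)methylidene]benzenesulfonamide | Cc1ccc(cc1)S(=O)(=O)/N=C/c1cn(S(=O)(=O)c2ccc(C)cc2)c2ccccc12 | intermediate
16 | 2-(6-bromo-1-tosylindol-3-yl)-3-(2,4-dimethoxybenzyl)-1,3-oxazol-3-ium-5-olate, the münchnone (not isolated) | [O-]c1c[n+](Cc2ccc(OC)cc2OC)c(o1)-c1cn(S(=O)(=O)c2ccc(C)cc2)c2cc(Br)ccc12 | intermediate
17 | 1-(6-bromo-1-tosylindol-3-yl)-7-(2,4-dimethoxybenzyl)-5-(1-tosylindol-3-yl)-6-tosyl-2-oxa-6,7-diazabicyclo[2.2.1]heptan-3-one, racemic, configuration at C5 not controlled and lost on aromatisation (not isolated) | O=C1OC2(c3cn(S(=O)(=O)c4ccc(C)cc4)c4cc(Br)ccc34)N(Cc3ccc(OC)cc3OC)C1C(c1cn(S(=O)(=O)c3ccc(C)cc3)c3ccccc13)N2S(=O)(=O)c1ccc(C)cc1 | intermediate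
18 | 1-(2,4-dimethoxybenzyl)-2-(6-bromo-1-tosylindol-3-yl)-4-(1-tosylindol-3-yl)imidazole | COc1ccc(Cn2cc(-c3cn(S(=O)(=O)c4ccc(C)cc4)c4ccccc34)nc2-c2cn(S(=O)(=O)c3ccc(C)cc3)c3cc(Br)ccc23)c(OC)c1 | intermediate
19 | 2-(6-bromo-1-tosyl-1H-indol-3-yl)-4-(1-tosyl-1H-indol-3-yl)-1H-imidazole | Cc1ccc(cc1)S(=O)(=O)n1cc(-c2nc(-c3cn(S(=O)(=O)c4ccc(C)cc4)c4ccccc34)c[nH]2)c2ccc(Br)cc21 | intermediate
20 | nortopsentin B, 2-(6-bromo-1H-indol-3-yl)-4-(1H-indol-3-yl)-1H-imidazole (achiral) | Brc1ccc2c(-c3nc(-c4c[nH]c5ccccc45)c[nH]3)c[nH]c2c1 | target

**Step count.** Total: 10 steps. Longest linear sequence: 7 steps (1, 2, 3, 5, 8, 9, 10).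

**Steps most likely to fail**

Step 8. The 4-unsubstituted mesoionic dipole may self-condense, or the activated acid may rearrange to an N-acylurea, faster than the imine captures it; the released sulfinic acid may also consume imine. The fallback drops the dipole and assembles the ring by a Debus–Radziszewski condensation. It sets out from aldehydes 13 and 2. Addition of MeMgBr to 13 (THF, −78 °C) should give racemic 1-(1-tosyl-1H-indol-3-yl)ethanol F1. Dess–Martin oxidation should give 3-acetyl-1-tosylindole F2. Riley oxidation with SeO2 (dioxane/H2O, 100 °C) should give (1-tosyl-1H-indol-3-yl)glyoxal F3, handled as its hydrate. Condensation of F3 with aldehyde 2 and excess NH4OAc (MeOH/THF, rt → 50 °C) places the aldehyde carbon at C2 and the ketone carbon at C4. The fallback rejoins the route at 19, so step 9 is bypassed as well.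

Step 9. Ionisation of the benzylic C–N bond of the protonated imidazole may be incomplete, or the benzylic cation may re-attach to a ring carbon. The fallback replaces acidolysis by oxidative debenzylation. It sets out from 18, which is treated with ceric ammonium nitrate (MeCN/H2O, 0 °C → rt). Single-electron oxidation of the dimethoxyarene, the most electron-rich ring present, and hydrolysis of the resulting benzylic cation should release the N–H imidazole. The fallback rejoins the route at 19 and makes no new intermediate.

Step 5. N-Acylation of the hindered, benzylated amine may be sluggish, with the acyl chloride lost to hydrolysis or to mixed-anhydride formation if the silyl ester is cleaved prematurely. The fallback uses an isolable ester that is removed under neutral conditions. It sets out from 8 and 4. Esterification of 8 (allyl alcohol, TMSCl, 50 °C) should give allyl N-(2,4-dimethoxybenzyl)glycinate F4. Acylation with 4 (Et3N, DMAP, CH2Cl2) should give allyl N-(6-bromo-1-tosylindole-3-carbonyl)-N-(2,4-dimethoxybenzyl)glycinate F5. Pd(PPh3)4 (cat.) with morpholine in THF at rt removes the allyl group without touching the sulfonamide, the benzyl group or, at this temperature, the aryl bromide. The fallback rejoins the route at 11.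

**Further compounds**

F1 | step 8 | racemic 1-(1-tosyl-1H-indol-3-yl)ethanol | CC(O)c1cn(S(=O)(=O)c2ccc(C)cc2)c2ccccc12
F2 | step 8 | 3-acetyl-1-tosyl-1H-indole | CC(=O)c1cn(S(=O)(=O)c2ccc(C)cc2)c2ccccc12
F3 | step 8 | (1-tosyl-1H-indol-3-yl)glyoxal | O=CC(=O)c1cn(S(=O)(=O)c2ccc(C)cc2)c2ccccc12
F0 | step 9 | none | none
F4 | step 5 | allyl N-(2,4-dimethoxybenzyl)glycinate | COc1ccc(CNCC(=O)OCC=C)c(OC)c1
F5 | step 5 | allyl N-(6-bromo-1-tosylindole-3-carbonyl)-N-(2,4-dimethoxybenzyl)glycinate | C=CCOC(=O)CN(Cc1ccc(OC)cc1OC)C(=O)c1cn(S(=O)(=O)c2ccc(C)cc2)c2cc(Br)ccc12
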